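**Retrosynthetic overview**
- The target is one unbranched 25-membered lactone ring (24 C and 1 O) with no stereocentre. The plan rests on reading its ring atoms as three blocks: C1–C2 (carbonyl and α-carbon) as an acrylate; C3–C14 as the twelve carbons of cyclododecene opened at its double bond; C15–C24 with the ring oxygen as the first ten carbons and the hydroxyl oxygen of undec-10-en-1-ol.
- Disconnections: retro-hydrogenation to the C2=C3 and C14=C15 olefins, both cut in one ring-opening/ring-closing metathesis, then the C1–O ester bond by acylation.
- Forward order: alcohol 1 and acid chloride 2 give diene ester 3. Ester 3 and cyclododecene 4 give, via open-chain triene 5, dienolide 6; this is the only ring-forming event and closes the 25-membered ring. Hydrogenation of 6 gives target 7.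

Key step: step 2

Assumption: commercial cyclododecene (cis/trans mixture) is used as bought. The new olefins in 5 and 6 are drawn E; the isolated one is expected as an E/Z mixture, which is of no consequence because step 3 removes both double bonds.

**Step 1**
Reactants: 1 undec-10-en-1-ol; 2 acryloyl chloride
Product: 3 undec-10-en-1-yl prop-2-enoate (undec-10-enyl acrylate)
Conditions: Et3N, CH2Cl2, 0 °C to rt, trace BHT as radical inhibitor
Reagents that add atoms: none
Why: O-acylation of an unhindered primary alcohol by an acid chloride with an amine base (nucleophilic acyl substitution) is fast at 0 °C and leaves the remote terminal olefin untouched.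

**Step 2**
Reactants: 3 undec-10-en-1-yl prop-2-enoate; 4 cyclododecene
Product: 6 (3E,15E)-1-oxacyclopentacosa-3,15-dien-2-one, via ring-opened triene acrylate 5 (not isolated)
Conditions: 4 (1.5 equiv), second-generation Grubbs catalyst RuCl2(=CHPh)(PCy3)(H2IMes) (5 mol %; H2IMes = 1,3-dimesitylimidazolidin-2-ylidene), CH2Cl2 (5 mM in 3), 40 °C, Ar sweep; then ethyl vinyl ether
Reagents that add atoms: none
Why: The ruthenium benzylidene initiates on the electron-rich terminal olefin of the undecenyl chain of 3, and the resulting alkyl alkylidene opens the twelve-membered carbocycle of 4 by [2+2] cycloaddition and cycloreversion, forming the C14=C15 olefin (acid numbering) and leaving the far chain end as a ruthenium alkylidene or, after exchange with a terminal olefin, as free triene 5. That alkylidene then reacts with the tethered acrylate in a macrocyclic ring-closing cross-metathesis that forms C2=C3 within the ring and closes the 25-membered lactone, the released Ru=CH2 re-entering the cycle with loss of ethylene. The closest known reaction type is ring-expansion metathesis of cycloalkenes with acrylate-terminated acyclic dienes under second-generation ruthenium carbene catalysis. The step needs one cycloalkene per diene and cyclisation instead of chain growth: the acrylate does not homodimerise and couples only with alkyl alkylidenes, whereas homodimers of the alkyl terminus and oligomers of 4 keep metathesis-active isolated olefins and are fed back, so the conjugated enoate is the sink and high dilution favours closure and the loss of any second C12 unit. No stereocentre is formed; the enoate is expected mainly E under thermodynamic control and both olefins are erased in step 3. Direct closure of 3 to the 13-membered enoate lactone should be slower because of that ring's strain and is further suppressed by the modest excess of 4.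

**Step 3**
Reactants: 6 (3E,15E)-1-oxacyclopentacosa-3,15-dien-2-one
Product: 7 1-oxacyclopentacosan-2-one (24-tetracosanolide)
Conditions: H2 (1 atm), 10 % Pd/C, EtOAc, rt
Reagents that add atoms: none
Why: Heterogeneous catalytic hydrogenation saturates both disubstituted olefins, conjugated and isolated, while the lactone is inert in a non-nucleophilic solvent, and no stereocentre arises.

**Compound list**
1 | undec-10-en-1-ol | OCCCCCCCCCC=C | starting material
2 | acryloyl chloride | C=CC(=O)Cl | starting material
3 | undec-10-en-1-yl prop-2-enoate | C=CC(=O)OCCCCCCCCCC=C | intermediate
4 | cyclododecene (cis/trans mixture) | C1=CCCCCCCCCCC1 | starting material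
5 | (10E)-tricosa-10,22-dien-1-yl prop-2-enoate (geometry may be mixed) | C=CC(=O)OCCCCCCCCC/C=C/CCCCCCCCCCC=C | intermediate
6 | (3E,15E)-1-oxacyclopentacosa-3,15-dien-2-one, i.e. (2E,14E)-tetracosa-2,14-dien-24-olide (isolated olefin may be E/Z) | O=C1/C=C/CCCCCCCCCC/C=C/CCCCCCCCCO1 | intermediate
7 | 1-oxacyclopentacosan-2-one (24-tetracosanolide) | O=C1CCCCCCCCCCCCCCCCCCCCCCCO1 | target

**Total step count:** 3
**Longest linear sequence:** 3 steps (1 → 3 → 6 → 7)

**Steps most likely to fail**

Step 2. Chain growth and mis-sized rings may outrun the one-to-one ring expansion: 3 may close without taking up the cycloalkene, two C12 units may be retained, or acyclic enoate-linked oligomers may form. The fallback gives up the metathesis macrocyclisation for a Wittig chain coupling followed by macrolactonisation. It sets out from 4 and comes back at 7. Ozonolysis of 4 with unsymmetrical work-up (O3, CH2Cl2/MeOH, NaHCO3, −78 °C; then Ac2O, Et3N) should give methyl 12-oxododecanoate F1. Commercial 12-bromododecan-1-ol and PPh3 in refluxing MeCN should give (12-hydroxydodecyl)triphenylphosphonium bromide F2. Its ylide (2 equiv NaN(SiMe3)2, THF, −78 to 0 °C) should add to F1 in a Wittig reaction to give methyl (12Z)-24-hydroxytetracos-12-enoate F3. Hydrogenation (H2, Pd/C, EtOAc) should give methyl 24-hydroxytetracosanoate F4, and saponification (LiOH, THF/H2O, then acid) should give 24-hydroxytetracosanoic acid F5. Yamaguchi macrolactonisation (2,4,6-trichlorobenzoyl chloride, Et3N, THF; slow addition to DMAP in refluxing toluene at high dilution) should then close the ring to 7.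

Step 1. Conjugate addition of chloride or amine to the acrylate, or radical polymerisation during acylation and purification, may erode the ester. The fallback keeps the acrylate masked until the end. It sets out from 1 and comes back at 3. Acylation of 1 with 3-chloropropanoyl chloride (pyridine, CH2Cl2, 0 °C) should give undec-10-en-1-yl 3-chloropropanoate F6. E1cB elimination of hydrogen chloride with Et3N in CH2Cl2 at rt should then unveil 3.

Step 3. Hydrogen uptake may stall through poisoning of the palladium surface by ruthenium residues carried over from step 2, leaving partly reduced material. The fallback is a metal-free diimide reduction (2-nitrobenzenesulfonylhydrazide, Et3N, CH2Cl2, rt, in excess), which transfers hydrogen to both olefins in a concerted way. It sets out from 6, comes back at 7 and makes no new compound (F0).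

**Further compounds**
F1 | step 2 | methyl 12-oxododecanoate | COC(=O)CCCCCCCCCCC=O
F2 | step 2 | (12-hydroxydodecyl)triphenylphosphonium bromide | OCCCCCCCCCCCC[P+](c1ccccc1)(c1ccccc1)c1ccccc1.[Br-]
F3 | step 2 | methyl (12Z)-24-hydroxytetracos-12-enoate | COC(=O)CCCCCCCCCC/C=C\CCCCCCCCCCCO
F4 | step 2 | methyl 24-hydroxytetracosanoate | COC(=O)CCCCCCCCCCCCCCCCCCCCCCCO
F5 | step 2 | 24-hydroxytetracosanoic acid | OC(=O)CCCCCCCCCCCCCCCCCCCCCCCO
F6 | step 1 | undec-10-en-1-yl 3-chloropropanoate | ClCCC(=O)OCCCCCCCCCC=C
F0 | step 3 | none | none
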